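**Plan**
- Retrosynthetic cuts, in order: the stilbene C=C at C5 (Horner–Wadsworth–Emmons), the aryl ether bond O1–C7a (intramolecular SNAr), the C2–C3 bond (Evans syn-aldol), and the C3–C3a bond as an aryl–CH2 bond (C–H borylation, then Suzuki–Miyaura coupling).
- Forward order: ring A is turned into an arylacetyl imide, the C2–C3 chain is joined by aldol addition to protected vanillin, the dihydrofuran ring is closed by O1–C7a formation, and the resorcinol ring is attached last by olefination.
- Stereochemistry: both centres come from one boron aldol directed by (R)-4-benzyl-1,3-oxazolidin-2-one. The (2R,3R) syn adduct becomes the (1R,2S) diol and then, with retention at both carbons, the (2R,3S)-trans ring.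
- Enabling feature: C7a of ring A (the benzo ring of the dihydrobenzofuran) is para to C5, the carbon that carries the stilbene bridge. Held as a formyl group, C5 activates a C7a–F bond for displacement by the oxygen on C2 and then serves as the olefination handle.

Key step: step 11

Remark: the core is numbered O1, C2 (aryl-bearing), C3 (hydroxymethyl-bearing), C3a, C4–C7, C7a, with C9 the hydroxymethyl carbon. The target is taken as the (2R,3S)-trans isomer that the SMILES encodes. 4-Fluoro-3-methoxybenzaldehyde, (R)-4-benzyl-1,3-oxazolidin-2-one, vanillin and methyl 3,5-dihydroxybenzoate are assumed to be commercial.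

**Step 1**
Reactants: 1 4-fluoro-3-methoxybenzaldehyde
Product: 2 2-(4-fluoro-3-methoxyphenyl)-1,3-dioxolane
Conditions: HOCH2CH2OH, p-TsOH·H2O (cat.), toluene, reflux, Dean–Stark trap
Reagents that add atoms: ethylene glycol, OCCO
Why: Acid-catalysed acetalisation with azeotropic removal of water masks the formyl group for the borylation, enolate and hydride steps that follow.

**Step 2**
Reactants: 2 2-(4-fluoro-3-methoxyphenyl)-1,3-dioxolane
Product: 3 2-[5-(1,3-dioxolan-2-yl)-2-fluoro-3-methoxyphenyl]-4,4,5,5-tetramethyl-1,3,2-dioxaborolane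
Conditions: B2pin2 (1.0 equiv), [Ir(OMe)(cod)]2 (1.5 mol %), 4,4'-di-tert-butyl-2,2'-bipyridine (3 mol %), THF, 65 °C
Reagents that add atoms: bis(pinacolato)diboron, CC1(C)OB(OC1(C)C)B1OC(C)(C)C(C)(C)O1
Why: Iridium-catalysed aromatic C–H borylation is sterically governed, and the only C–H not ortho to the dioxolanyl or methoxy group is the one next to fluorine, a small substituent that also favours borylation at its ortho position electronically.

**Step 3**
Reactants: 3 2-[5-(1,3-dioxolan-2-yl)-2-fluoro-3-methoxyphenyl]-4,4,5,5-tetramethyl-1,3,2-dioxaborolane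
Product: 4 ethyl 2-[5-(1,3-dioxolan-2-yl)-2-fluoro-3-methoxyphenyl]acetate
Conditions: BrCH2CO2Et, Pd2(dba)3 (2 mol %), P(o-tol)3 (8 mol %), K3PO4, THF/H2O, 60 °C
Reagents that add atoms: ethyl bromoacetate, CCOC(=O)CBr
Why: Suzuki–Miyaura sp2–sp3 coupling of an arylboronate with an α-bromo ester forms the aryl–CH2 bond (the future C3–C3a bond) under mildly basic conditions that leave the acetal and the C–F bond alone.

**Step 4**
Reactants: 4 ethyl 2-[5-(1,3-dioxolan-2-yl)-2-fluoro-3-methoxyphenyl]acetate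
Product: 5 2-[5-(1,3-dioxolan-2-yl)-2-fluoro-3-methoxyphenyl]acetic acid
Conditions: LiOH·H2O, THF/H2O (3:1), rt; then cold 1 M HCl to pH 4, 0 °C
Reagents that add atoms: lithium hydroxide, [Li+].[OH-]
Why: Ester saponification proceeds in base, to which the dioxolane is inert, and brief cold acidification to pH 4 should free the acid without hydrolysing the acetal.

**Step 5**
Reactants: 5 2-[5-(1,3-dioxolan-2-yl)-2-fluoro-3-methoxyphenyl]acetic acid; 6 (R)-4-benzyl-1,3-oxazolidin-2-one
Product: 8 (R)-4-benzyl-3-{2-[5-(1,3-dioxolan-2-yl)-2-fluoro-3-methoxyphenyl]acetyl}-1,3-oxazolidin-2-one, via mixed pivalic anhydride 7 (not isolated)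
Conditions: PivCl, Et3N, THF, −20 °C; then 6, LiCl, −20 °C to rt
Reagents that add atoms: none
Why: N-Acylation of the oxazolidinone through the mixed pivalic anhydride under LiCl/Et3N activation avoids strong base and the ketene formation to which arylacetyl derivatives are prone.

**Step 6**
Reactants: 9 vanillin (4-hydroxy-3-methoxybenzaldehyde)
Product: 10 3-methoxy-4-(methoxymethoxy)benzaldehyde
Conditions: MOMCl, iPr2NEt, CH2Cl2, 0 °C to rt
Reagents that add atoms: chloromethyl methyl ether, COCCl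
Why: O-Alkylation of the phenol gives a methoxymethyl ether that is stable to boron enolates, hydride and strong base and keeps the later benzylic alcohol non-phenolic.

**Step 7**
Reactants: 8 (R)-4-benzyl-3-{2-[5-(1,3-dioxolan-2-yl)-2-fluoro-3-methoxyphenyl]acetyl}-1,3-oxazolidin-2-one; 10 3-methoxy-4-(methoxymethoxy)benzaldehyde
Product: 13 (R)-4-benzyl-3-{(2R,3R)-2-[5-(1,3-dioxolan-2-yl)-2-fluoro-3-methoxyphenyl]-3-hydroxy-3-[3-methoxy-4-(methoxymethoxy)phenyl]propanoyl}-1,3-oxazolidin-2-one, via Z-dibutylboron enolate 11 (not isolated), via dibutylboron aldolate 12 (not isolated)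
Conditions: Bu2BOTf (1.2 equiv), iPr2NEt (1.4 equiv), CH2Cl2, −78 to 0 °C; then 10, −78 to 0 °C; then pH 7 buffer, MeOH, 30% H2O2, 0 °C
Reagents that add atoms: none
Why: In this Evans syn-aldol, soft enolisation gives the Z-boron enolate, which adds to the aldehyde through a closed Zimmerman–Traxler chair with the auxiliary carbonyl turned away from the enolate oxygen and the aldehyde on the face opposite the benzyl group, so the (R)-auxiliary should set both new centres as the (2R,3R) syn diad while the excess amine buffers the acetal against the boron triflate.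

**Step 8**
Reactants: 13 (R)-4-benzyl-3-{(2R,3R)-2-[5-(1,3-dioxolan-2-yl)-2-fluoro-3-methoxyphenyl]-3-hydroxy-3-[3-methoxy-4-(methoxymethoxy)phenyl]propanoyl}-1,3-oxazolidin-2-one
Product: 14 (1R,2S)-2-[5-(1,3-dioxolan-2-yl)-2-fluoro-3-methoxyphenyl]-1-[3-methoxy-4-(methoxymethoxy)phenyl]propane-1,3-diol
Conditions: LiBH4, MeOH (1 equiv), THF, 0 °C
Reagents that add atoms: none
Why: Reductive cleavage of the N-acyl oxazolidinone by LiBH4 attacks the exocyclic carbonyl, releases the auxiliary for recovery and leaves both stereocentres untouched, the change of the C2 descriptor from R to S being only a change in substituent priorities.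

**Step 9**
Reactants: 14 (1R,2S)-2-[5-(1,3-dioxolan-2-yl)-2-fluoro-3-methoxyphenyl]-1-[3-methoxy-4-(methoxymethoxy)phenyl]propane-1,3-diol
Product: 15 (1R,2S)-2-[5-(1,3-dioxolan-2-yl)-2-fluoro-3-methoxyphenyl]-1-[3-methoxy-4-(methoxymethoxy)phenyl]-3-[(triisopropylsilyl)oxy]propan-1-ol
Conditions: TIPSCl (1.1 equiv), imidazole, CH2Cl2, 0 °C to rt
Reagents that add atoms: chlorotriisopropylsilane, CC(C)[Si](Cl)(C(C)C)C(C)C
Why: Silylation with the bulky triisopropylsilyl chloride discriminates sterically for the primary hydroxyl over the secondary benzylic one.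

**Step 10**
Reactants: 15 (1R,2S)-2-[5-(1,3-dioxolan-2-yl)-2-fluoro-3-methoxyphenyl]-1-[3-methoxy-4-(methoxymethoxy)phenyl]-3-[(triisopropylsilyl)oxy]propan-1-ol
Product: 16 4-fluoro-3-[(1R,2S)-1-hydroxy-1-[3-methoxy-4-(methoxymethoxy)phenyl]-3-[(triisopropylsilyl)oxy]propan-2-yl]-5-methoxybenzaldehyde
Conditions: PPTS (0.2 equiv), acetone/H2O (10:1), 45 °C
Reagents that add atoms: water, O
Why: Pyridinium-acid-catalysed acetal hydrolysis frees the aryl aldehyde under conditions too mild to cleave the aryl methoxymethyl ether or the silyl ether or to ionise the non-phenolic benzylic alcohol.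

**Step 11**
Reactants: 16 4-fluoro-3-[(1R,2S)-1-hydroxy-1-[3-methoxy-4-(methoxymethoxy)phenyl]-3-[(triisopropylsilyl)oxy]propan-2-yl]-5-methoxybenzaldehyde
Product: 18 (2R,3S)-7-methoxy-2-[3-methoxy-4-(methoxymethoxy)phenyl]-3-{[(triisopropylsilyl)oxy]methyl}-2,3-dihydro-1-benzofuran-5-carbaldehyde, via potassium alkoxide 17 (not isolated)
Conditions: KN(SiMe3)2 (1.05 equiv), 18-crown-6, THF (0.02 M), −78 °C to rt
Reagents that add atoms: none
Why: KN(SiMe3)2 deprotonates the only free hydroxyl to give alkoxide 17, which adds to C7a ipso to fluorine; the Meisenheimer anion is delocalised onto the para formyl oxygen at C5 and collapses by loss of fluoride (addition–elimination SNAr). The closest known reaction type is the intramolecular etherification of para-acyl fluoroarenes by alkoxides. The dihydrofuran ring closes in a 5-exo mode, the tether O–C2–C3–C3a delivering the oxygen to the adjacent ring carbon C7a. No stereocentre is created and no bond to C2 or C3 is broken, so the (1R,2S) syn diad of 16 is carried with retention into the (2R,3S) trans ring, in which the aryl and silyloxymethyl groups stay apart. The step needs chemoselection between the C2 and C9 oxygens, either of which could close a five-membered ring, and this is secured by the bulky triisopropylsilyl ether on C9, which resists 1,3-migration to the neighbouring alkoxide; one equivalent of base, low temperature and high dilution should hold back hydride transfer to the formyl group and intermolecular substitution.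

**Step 12**
Reactants: 19 methyl 3,5-dihydroxybenzoate
Product: 20 methyl 3,5-bis(methoxymethoxy)benzoate
Conditions: MOMCl (2.5 equiv), iPr2NEt, CH2Cl2, 0 °C to rt
Reagents that add atoms: chloromethyl methyl ether, COCCl
Why: Double O-alkylation of the phenols installs base-stable methoxymethyl ethers that are removed together with the vanillyl one at the end.

**Step 13**
Reactants: 20 methyl 3,5-bis(methoxymethoxy)benzoate
Product: 21 [3,5-bis(methoxymethoxy)phenyl]methanol
Conditions: LiAlH4, THF, 0 °C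
Reagents that add atoms: none
Why: Hydride reduction of the benzoate ester to the benzylic alcohol does not touch the acetal-type ethers.

**Step 14**
Reactants: 21 [3,5-bis(methoxymethoxy)phenyl]methanol
Product: 22 1-(bromomethyl)-3,5-bis(methoxymethoxy)benzene
Conditions: CBr4, PPh3, CH2Cl2, 0 °C
Reagents that add atoms: tetrabromomethane, BrC(Br)(Br)Br
Why: The Appel reaction converts the benzylic alcohol into the bromide under essentially neutral conditions that the methoxymethyl ethers tolerate.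

**Step 15**
Reactants: 22 1-(bromomethyl)-3,5-bis(methoxymethoxy)benzene
Product: 23 diethyl [3,5-bis(methoxymethoxy)benzyl]phosphonate
Conditions: P(OEt)3 (neat), 130 °C
Reagents that add atoms: triethyl phosphite, CCOP(OCC)OCC
Why: The Michaelis–Arbuzov reaction of a benzylic bromide with triethyl phosphite gives the phosphonate with loss of volatile bromoethane.

**Step 16**
Reactants: 18 (2R,3S)-7-methoxy-2-[3-methoxy-4-(methoxymethoxy)phenyl]-3-{[(triisopropylsilyl)oxy]methyl}-2,3-dihydro-1-benzofuran-5-carbaldehyde; 23 diethyl [3,5-bis(methoxymethoxy)benzyl]phosphonate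
Product: 25 (2R,3S)-5-{(E)-2-[3,5-bis(methoxymethoxy)phenyl]ethenyl}-7-methoxy-2-[3-methoxy-4-(methoxymethoxy)phenyl]-3-{[(triisopropylsilyl)oxy]methyl}-2,3-dihydro-1-benzofuran, via potassium phosphonate carbanion 24 (not isolated)
Conditions: 23, KOtBu, THF, 0 °C; then 18, 0 °C to rt
Reagents that add atoms: none
Why: Horner–Wadsworth–Emmons olefination of a non-enolisable aryl aldehyde with a benzylphosphonate anion is reversible in the addition step and should deliver the E-stilbene, and the C3–H, which is meta to the activating carbon, is not acidic enough to epimerise.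

**Step 17**
Reactants: 25 (2R,3S)-5-{(E)-2-[3,5-bis(methoxymethoxy)phenyl]ethenyl}-7-methoxy-2-[3-methoxy-4-(methoxymethoxy)phenyl]-3-{[(triisopropylsilyl)oxy]methyl}-2,3-dihydro-1-benzofuran
Product: 26 [(2R,3S)-5-{(E)-2-[3,5-bis(methoxymethoxy)phenyl]ethenyl}-7-methoxy-2-[3-methoxy-4-(methoxymethoxy)phenyl]-2,3-dihydro-1-benzofuran-3-yl]methanol
Conditions: Bu4NF, THF, 0 °C to rt; aqueous work-up
Reagents that add atoms: none
Why: Fluoride-induced desilylation, driven by the strong Si–F bond, frees the C9 alcohol without affecting the methoxymethyl ethers or the stilbene.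

**Step 18**
Reactants: 26 [(2R,3S)-5-{(E)-2-[3,5-bis(methoxymethoxy)phenyl]ethenyl}-7-methoxy-2-[3-methoxy-4-(methoxymethoxy)phenyl]-2,3-dihydro-1-benzofuran-3-yl]methanol
Product: 27 Gnetofuran A, 5-{(E)-2-[(2R,3S)-2-(4-hydroxy-3-methoxyphenyl)-3-(hydroxymethyl)-7-methoxy-2,3-dihydro-1-benzofuran-5-yl]ethenyl}benzene-1,3-diol
Conditions: HCl (1.25 M in MeOH), rt
Reagents that add atoms: none
Why: Acid-catalysed acetal exchange with methanol removes the three aryl methoxymethyl ethers as dimethoxymethane, and because the trans ring is the thermodynamic isomer, any reversible ionisation at C2 should return the configuration dictated by the untouched C3 centre.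

**Compound list**
1 | 4-fluoro-3-methoxybenzaldehyde | COc1cc(C=O)ccc1F | starting material
2 | 2-(4-fluoro-3-methoxyphenyl)-1,3-dioxolane | COc1cc(C2OCCO2)ccc1F | intermediate
3 | 2-[5-(1,3-dioxolan-2-yl)-2-fluoro-3-methoxyphenyl]-4,4,5,5-tetramethyl-1,3,2-dioxaborolane | COc1cc(C2OCCO2)cc(B3OC(C)(C)C(C)(C)O3)c1F | intermediate
4 | ethyl 2-[5-(1,3-dioxolan-2-yl)-2-fluoro-3-methoxyphenyl]acetate | CCOC(=O)Cc1cc(C2OCCO2)cc(OC)c1F | intermediate
5 | 2-[5-(1,3-dioxolan-2-yl)-2-fluoro-3-methoxyphenyl]acetic acid | OC(=O)Cc1cc(C2OCCO2)cc(OC)c1F | intermediate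
6 | (R)-4-benzyl-1,3-oxazolidin-2-one | O=C1N[C@H](Cc2ccccc2)CO1 | starting material
7 | 2-[5-(1,3-dioxolan-2-yl)-2-fluoro-3-methoxyphenyl]acetic pivalic anhydride | CC(C)(C)C(=O)OC(=O)Cc1cc(C2OCCO2)cc(OC)c1F | intermediate
8 | (R)-4-benzyl-3-{2-[5-(1,3-dioxolan-2-yl)-2-fluoro-3-methoxyphenyl]acetyl}-1,3-oxazolidin-2-one | O=C(Cc1cc(C2OCCO2)cc(OC)c1F)N1C(=O)OC[C@H]1Cc1ccccc1 | intermediate
9 | vanillin (4-hydroxy-3-methoxybenzaldehyde) | COc1cc(C=O)ccc1O | starting material
10 | 3-methoxy-4-(methoxymethoxy)benzaldehyde | COCOc1ccc(C=O)cc1OC | intermediate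
11 | Z-dibutylboron enolate of 8 | CCCCB(CCCC)O/C(=C\c1cc(C2OCCO2)cc(OC)c1F)N1C(=O)OC[C@H]1Cc1ccccc1 | intermediate
12 | O-dibutylboryl aldolate of 13, (2R,3R) | O=C([C@H](c1cc(C2OCCO2)cc(OC)c1F)[C@@H](OB(CCCC)CCCC)c1ccc(OCOC)c(OC)c1)N1C(=O)OC[C@H]1Cc1ccccc1 | intermediate
13 | (R)-4-benzyl-3-{(2R,3R)-2-[5-(1,3-dioxolan-2-yl)-2-fluoro-3-methoxyphenyl]-3-hydroxy-3-[3-methoxy-4-(methoxymethoxy)phenyl]propanoyl}-1,3-oxazolidin-2-one | O=C([C@H](c1cc(C2OCCO2)cc(OC)c1F)[C@@H](O)c1ccc(OCOC)c(OC)c1)N1C(=O)OC[C@H]1Cc1ccccc1 | intermediate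
14 | (1R,2S)-2-[5-(1,3-dioxolan-2-yl)-2-fluoro-3-methoxyphenyl]-1-[3-methoxy-4-(methoxymethoxy)phenyl]propane-1,3-diol | OC[C@H](c1cc(C2OCCO2)cc(OC)c1F)[C@@H](O)c1ccc(OCOC)c(OC)c1 | intermediate
15 | (1R,2S)-2-[5-(1,3-dioxolan-2-yl)-2-fluoro-3-methoxyphenyl]-1-[3-methoxy-4-(methoxymethoxy)phenyl]-3-[(triisopropylsilyl)oxy]propan-1-ol | CC(C)[Si](OC[C@H](c1cc(C2OCCO2)cc(OC)c1F)[C@@H](O)c1ccc(OCOC)c(OC)c1)(C(C)C)C(C)C | intermediate
16 | 4-fluoro-3-[(1R,2S)-1-hydroxy-1-[3-methoxy-4-(methoxymethoxy)phenyl]-3-[(triisopropylsilyl)oxy]propan-2-yl]-5-methoxybenzaldehyde | COCOc1ccc([C@H](O)[C@H](CO[Si](C(C)C)(C(C)C)C(C)C)c2cc(C=O)cc(OC)c2F)cc1OC | intermediate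
17 | potassium alkoxide of 16 | COCOc1ccc([C@H]([O-])[C@H](CO[Si](C(C)C)(C(C)C)C(C)C)c2cc(C=O)cc(OC)c2F)cc1OC.[K+] | intermediate
18 | (2R,3S)-7-methoxy-2-[3-methoxy-4-(methoxymethoxy)phenyl]-3-{[(triisopropylsilyl)oxy]methyl}-2,3-dihydro-1-benzofuran-5-carbaldehyde | COCOc1ccc([C@@H]2Oc3c(OC)cc(C=O)cc3[C@H]2CO[Si](C(C)C)(C(C)C)C(C)C)cc1OC | intermediate
19 | methyl 3,5-dihydroxybenzoate | COC(=O)c1cc(O)cc(O)c1 | starting material
20 | methyl 3,5-bis(methoxymethoxy)benzoate | COCOc1cc(OCOC)cc(C(=O)OC)c1 | intermediate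
21 | [3,5-bis(methoxymethoxy)phenyl]methanol | COCOc1cc(CO)cc(OCOC)c1 | intermediate
22 | 1-(bromomethyl)-3,5-bis(methoxymethoxy)benzene | COCOc1cc(CBr)cc(OCOC)c1 | intermediate
23 | diethyl [3,5-bis(methoxymethoxy)benzyl]phosphonate | CCOP(=O)(Cc1cc(OCOC)cc(OCOC)c1)OCC | intermediate
24 | potassium salt of the benzylic carbanion of 23 | CCOP(=O)([CH-]c1cc(OCOC)cc(OCOC)c1)OCC.[K+] | intermediate
25 | (2R,3S)-5-{(E)-2-[3,5-bis(methoxymethoxy)phenyl]ethenyl}-7-methoxy-2-[3-methoxy-4-(methoxymethoxy)phenyl]-3-{[(triisopropylsilyl)oxy]methyl}-2,3-dihydro-1-benzofuran | COCOc1ccc([C@@H]2Oc3c(OC)cc(/C=C/c4cc(OCOC)cc(OCOC)c4)cc3[C@H]2CO[Si](C(C)C)(C(C)C)C(C)C)cc1OC | intermediate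
26 | [(2R,3S)-5-{(E)-2-[3,5-bis(methoxymethoxy)phenyl]ethenyl}-7-methoxy-2-[3-methoxy-4-(methoxymethoxy)phenyl]-2,3-dihydro-1-benzofuran-3-yl]methanol | COCOc1ccc([C@@H]2Oc3c(OC)cc(/C=C/c4cc(OCOC)cc(OCOC)c4)cc3[C@H]2CO)cc1OC | intermediate
27 | Gnetofuran A, 5-{(E)-2-[(2R,3S)-2-(4-hydroxy-3-methoxyphenyl)-3-(hydroxymethyl)-7-methoxy-2,3-dihydro-1-benzofuran-5-yl]ethenyl}benzene-1,3-diol | COc1cc([C@@H]2Oc3c(OC)cc(/C=C/c4cc(O)cc(O)c4)cc3[C@H]2CO)ccc1O | target

**Step count**
Total steps: 18. Longest linear sequence: 13 steps (steps 1–5, 7–11 and 16–18); steps 6 and 12–15 make the two side fragments.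

**Steps most likely to fail**

Step 11. The secondary alkoxide may transfer hydride to the formyl group of a second molecule or add to it, or silicon may shift to the C2 oxygen and let the C9 oxygen close the isomeric ring, before fluoride is displaced. The fallback sets out from 16 and exchanges the formyl group for a nitrile, an equally strong para activator that neither accepts hydride nor adds alkoxide. I2 in aqueous NH3/THF at rt should convert the aldehyde directly into 4-fluoro-3-[(1R,2S)-1-hydroxy-1-[3-methoxy-4-(methoxymethoxy)phenyl]-3-[(triisopropylsilyl)oxy]propan-2-yl]-5-methoxybenzonitrile F1. KN(SiMe3)2 in THF then closes the ring by the same substitution at C7a to give (2R,3S)-7-methoxy-2-[3-methoxy-4-(methoxymethoxy)phenyl]-3-{[(triisopropylsilyl)oxy]methyl}-2,3-dihydro-1-benzofuran-5-carbonitrile F2. Reduction with iBu2AlH in toluene at −78 °C and hydrolysis of the aldimine with cold 1 M HCl brings the route back at 18.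

Step 7. The boron triflate may open the dioxolane, or the α-aryl boron aldolate may revert and erode the syn selectivity during reaction or work-up. The fallback sets out from 5, which is coupled (EDC·HCl, DMAP, CH2Cl2) with 4-benzyl-1,3-thiazolidine-2-thione, as the enantiomer chosen for the (2R,3R) adduct, to give 4-benzyl-3-{2-[5-(1,3-dioxolan-2-yl)-2-fluoro-3-methoxyphenyl]acetyl}-1,3-thiazolidine-2-thione F3. Its tin enolate (Sn(OTf)2, N-ethylpiperidine, CH2Cl2, −78 °C) adds to 10 through a chelated chair. The addition should give (2R,3R)-1-(4-benzyl-2-thioxo-1,3-thiazolidin-3-yl)-2-[5-(1,3-dioxolan-2-yl)-2-fluoro-3-methoxyphenyl]-3-hydroxy-3-[3-methoxy-4-(methoxymethoxy)phenyl]propan-1-one F4. NaBH4 in THF/EtOH cleaves the thioimide directly, and the route is rejoined at diol 14.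

Step 3. Protodeboronation of the ortho-fluoro arylboronate, or slow transmetalation of the pinacol ester, may outrun coupling with the α-bromo ester. The fallback sets out from 3 and reverses the polarity of the coupling. Ipso-iodination (NaI, TsNClNa, aqueous THF, rt) gives 2-(4-fluoro-3-iodo-5-methoxyphenyl)-1,3-dioxolane F5. A Negishi-type coupling with the Reformatsky reagent BrZnCH2CO2Et (Pd(dba)2, XPhos, THF, 60 °C) then arrives at ester 4.

**Further compounds**
F1 | step 11 | 4-fluoro-3-[(1R,2S)-1-hydroxy-1-[3-methoxy-4-(methoxymethoxy)phenyl]-3-[(triisopropylsilyl)oxy]propan-2-yl]-5-methoxybenzonitrile | COCOc1ccc([C@H](O)[C@H](CO[Si](C(C)C)(C(C)C)C(C)C)c2cc(C#N)cc(OC)c2F)cc1OC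
F2 | step 11 | (2R,3S)-7-methoxy-2-[3-methoxy-4-(methoxymethoxy)phenyl]-3-{[(triisopropylsilyl)oxy]methyl}-2,3-dihydro-1-benzofuran-5-carbonitrile | COCOc1ccc([C@@H]2Oc3c(OC)cc(C#N)cc3[C@H]2CO[Si](C(C)C)(C(C)C)C(C)C)cc1OC
F3 | step 7 | 4-benzyl-3-{2-[5-(1,3-dioxolan-2-yl)-2-fluoro-3-methoxyphenyl]acetyl}-1,3-thiazolidine-2-thione (hand of the auxiliary not drawn here or in F4) | O=C(Cc1cc(C2OCCO2)cc(OC)c1F)N1C(=S)SCC1Cc1ccccc1
F4 | step 7 | (2R,3R)-1-(4-benzyl-2-thioxo-1,3-thiazolidin-3-yl)-2-[5-(1,3-dioxolan-2-yl)-2-fluoro-3-methoxyphenyl]-3-hydroxy-3-[3-methoxy-4-(methoxymethoxy)phenyl]propan-1-one | O=C([C@H](c1cc(C2OCCO2)cc(OC)c1F)[C@@H](O)c1ccc(OCOC)c(OC)c1)N1C(=S)SCC1Cc1ccccc1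
F5 | step 3 | 2-(4-fluoro-3-iodo-5-methoxyphenyl)-1,3-dioxolane | COc1cc(C2OCCO2)cc(I)c1F
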